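**Plan**

- Retrosynthesis: the two aryl C–Br bonds, the phenol O–H (masked as OCH3) and the C2 methyl (taken back to CHO) are adjusted first. The C1–C2 bond between the two quaternary carbons of the bicyclo[3.1.0]hexane is then cut by reversing a 1,2-shift, which reopens a cyclohexene oxide. Last come the aryl–C bond (enolate arylation) and the cyclopropane CH2 (carbenoid transfer).
- Enabling feature (core numbered as 2-aryl-1,2-dimethylbicyclo[3.1.0]hexane, C6 = cyclopropane CH2): quaternary C2 is benzylic and directly bonded to the quaternary cyclopropane carbon C1. The C1–C2 bond can therefore be made by letting C1 shift onto a benzylic cationic carbon from its neighbour in a six-membered ring, the extruded ring carbon surviving as CHO and later as the C2 methyl.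
- Forward order of rings: the cyclohexene is bought; the cyclopropane is closed on it (step 2); the arene is joined (step 4); the oxirane is closed (step 7); the six-membered ring contracts to the cyclopentane (step 8); three functional-group steps finish.
- Stereochemistry: a CBS reduction sets one carbinol centre, which directs the cyclopropanation (target C1 and C5) and is then oxidised away. The cyclopropane directs the epoxidation, and the stereospecific shift translates the oxirane configuration into C2.

Key step: step 8

Numbering remark: in compounds 4–10 the locants are those of bicyclo[4.1.0]heptane (C7 = cyclopropane CH2); in 12–16 they are those of bicyclo[3.1.0]hexane (C6 = cyclopropane CH2). Heptane C1, C6, C7, C3 and C2 become hexane C1, C5, C6, C2 and the formyl carbon.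

**Route**

Step 1
Reactants: 1 2-methylcyclohex-2-en-1-one
Product: 2 (R)-2-methylcyclohex-2-en-1-ol
Conditions: (S)-Me-CBS oxazaborolidine [(S)-1-methyl-3,3-diphenyltetrahydro-1H,3H-pyrrolo[1,2-c][1,3,2]oxazaborole] (10 mol%), BH3·SMe2, THF, −20 °C; aqueous work-up
Reagents that add atoms: none
Why: Corey–Bakshi–Shibata reduction, in which the catalyst–borane complex binds the carbonyl oxygen anti to the larger α-methylvinyl flank and delivers hydride to one face, so the (S)-catalyst should give the R carbinol by exclusive 1,2-reduction.

Step 2
Reactants: 2 (R)-2-methylcyclohex-2-en-1-ol; 3 diiodomethane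
Product: 4 (1S,2R,6R)-1-methylbicyclo[4.1.0]heptan-2-ol (OH cis to the cyclopropane CH2)
Conditions: Et2Zn, CH2I2, CH2Cl2, 0 °C → rt
Reagents that add atoms: none
Why: Hydroxyl-directed Simmons–Smith cyclopropanation (Furukawa conditions), in which the zinc-bound oxygen delivers the carbenoid to the alkene face it occupies, so the new CH2 ends cis to OH and the carbinol centre dictates C1 and C6.

Step 3
Reactants: 4 (1S,2R,6R)-1-methylbicyclo[4.1.0]heptan-2-ol
Product: 5 (1S,6R)-1-methylbicyclo[4.1.0]heptan-2-one
Conditions: Dess–Martin periodinane, CH2Cl2, 0 °C → rt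
Reagents that add atoms: none
Why: Dess–Martin oxidation of a secondary alcohol, which removes the directing carbinol centre once it has done its work, while C1 carries no hydrogen and C6 is remote from the carbonyl, so neither can epimerise.

Step 4
Reactants: 5 (1S,6R)-1-methylbicyclo[4.1.0]heptan-2-one; 6 2-bromo-5-methylanisole (1-bromo-2-methoxy-4-methylbenzene)
Product: 7 (1S,3RS,6R)-3-(2-methoxy-4-methylphenyl)-1-methylbicyclo[4.1.0]heptan-2-one (mixture of C3 epimers)
Conditions: Pd(OAc)2 (2 mol%), 2-dicyclohexylphosphino-2′-methylbiphenyl (4 mol%), NaOtBu, toluene, 80 °C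
Reagents that add atoms: none
Why: Pd-catalysed α-arylation of a ketone enolate (oxidative addition of 6 to zerovalent palladium, enolate transfer, reductive elimination), regiodefined because C1 is quaternary and only C3 can enolise; the product rests as its enolate and resists a second arylation, and the C3 configuration is irrelevant because step 5 erases it.

Step 5
Reactants: 7 (1S,3RS,6R)-3-(2-methoxy-4-methylphenyl)-1-methylbicyclo[4.1.0]heptan-2-one
Product: 9 (1S,6R)-3-(2-methoxy-4-methylphenyl)-1-methylbicyclo[4.1.0]hept-2-en-2-yl trifluoromethanesulfonate, via potassium enolate 8 (not isolated)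
Conditions: KN(SiMe3)2, THF, −78 °C; then PhNTf2, −78 °C → rt
Reagents that add atoms: N-phenylbis(trifluoromethanesulfonimide), O=S(=O)(N(c1ccccc1)S(=O)(=O)C(F)(F)F)C(F)(F)F
Why: Enolate O-sulfonylation, in which the benzylic C3–H is the only α-hydrogen and the potassium enolate reacts at oxygen with the triflimide to give the single, tetrasubstituted enol triflate.

Step 6
Reactants: 9 (1S,6R)-3-(2-methoxy-4-methylphenyl)-1-methylbicyclo[4.1.0]hept-2-en-2-yl trifluoromethanesulfonate
Product: 10 (1S,6R)-3-(2-methoxy-4-methylphenyl)-1-methylbicyclo[4.1.0]hept-2-ene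
Conditions: Pd(OAc)2 (5 mol%), PPh3 (10 mol%), HCO2H, Bu3N, DMF, 60 °C
Reagents that add atoms: none
Why: Pd-catalysed formate reduction of an enol triflate (oxidative addition to zerovalent palladium, formate exchange, loss of CO2, C–H reductive elimination), which replaces OTf by H without moving the double bond and leaves the cyclopropane and the aryl ether alone.

Step 7
Reactants: 10 (1S,6R)-3-(2-methoxy-4-methylphenyl)-1-methylbicyclo[4.1.0]hept-2-ene
Product: 11 (1S,2R,4R,7R)-4-(2-methoxy-4-methylphenyl)-1-methyl-3-oxatricyclo[5.1.0.0^2,4]octane (the 2,3-epoxide of 10, oxygen anti to the cyclopropane CH2)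
Conditions: dimethyldioxirane (acetone solution), CH2Cl2, −20 → 0 °C; evaporate and use crude
Reagents that add atoms: dimethyldioxirane, CC1(C)OO1
Why: Dioxirane epoxidation (concerted oxygen transfer under neutral, acid-free conditions) of an electron-rich trisubstituted styrene, in which the cyclopropane CH2 leans over one face of the C2=C3 bond while the C1 methyl lies near the ring plane pointing away, so the oxidant should enter anti to the cyclopropane and set both oxirane carbons.

Step 8
Reactants: 11 (1S,2R,4R,7R)-4-(2-methoxy-4-methylphenyl)-1-methyl-3-oxatricyclo[5.1.0.0^2,4]octane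
Product: 12 (1S,2S,5R)-2-(2-methoxy-4-methylphenyl)-1-methylbicyclo[3.1.0]hexane-2-carbaldehyde
Conditions: BF3·OEt2 (0.2 equiv), CH2Cl2, −78 °C, short reaction time; Et3N, then aq. NaHCO3
Reagents that add atoms: none
Why: BF3 binds the oxirane oxygen and the benzylic C–O bond, weakened by the ortho-methoxy, para-methyl arene, ionises while the σ-bond from the oxirane CH carbon to the quaternary cyclopropane carbon shifts onto the benzylic carbon, the CH carbon becoming the formyl group. This is the Lewis acid-promoted Meinwald (semipinacol) rearrangement by which 1-arylcyclohexene oxides contract to 1-arylcyclopentanecarbaldehydes. The cyclopentane ring is closed by ring contraction through a three-centre suprafacial 1,2-shift, not by an end-to-end cyclisation, and the cyclopropane stays intact. The one new stereocentre, the benzylic quaternary carbon, is controlled by the oxirane configuration: the migrating carbon keeps its own configuration and enters on the face opposite the departing oxygen, so the anti epoxide places the aryl group syn and the formyl group anti to the cyclopropane CH2. The step needs C–O cleavage at the benzylic rather than the cyclopropylcarbinyl carbon, which the electron-rich arene secures, and carbon shift rather than hydride shift, which is favoured because at the moment of ring opening the retained C–O bond is pseudo-axial and the ring bond, not the C–H bond, leans toward the empty benzylic orbital, the low temperature keeping the ion pair from relaxing. Ketone formed by a stray hydride shift would be compound 7 and could be returned to step 5.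

Step 9
Reactants: 12 (1S,2S,5R)-2-(2-methoxy-4-methylphenyl)-1-methylbicyclo[3.1.0]hexane-2-carbaldehyde
Product: 14 1-[(1S,2R,5R)-1,2-dimethylbicyclo[3.1.0]hexan-2-yl]-2-methoxy-4-methylbenzene, via hydrazone 13 (not isolated)
Conditions: N2H4·H2O, diethylene glycol, 130 °C; then KOH, 200 °C (water distilled off)
Reagents that add atoms: none
Why: Wolff–Kishner reduction in its Huang-Minlon form, with the hydrazone formed before base is added so that the non-enolisable aldehyde cannot disproportionate; the formyl carbon has no configuration to lose, the transient carbanion is not attached to the cyclopropane, and any O-demethylation here would only anticipate step 10.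

Step 10
Reactants: 14 1-[(1S,2R,5R)-1,2-dimethylbicyclo[3.1.0]hexan-2-yl]-2-methoxy-4-methylbenzene
Product: 15 2-[(1S,2R,5R)-1,2-dimethylbicyclo[3.1.0]hexan-2-yl]-5-methylphenol
Conditions: NaSEt, DMF, 140 °C; aq. NH4Cl work-up
Reagents that add atoms: none
Why: Nucleophilic demethylation (SN2 attack of ethanethiolate on the O-methyl carbon), chosen because it is basic and so avoids the acid-induced addition of the free phenol to the neighbouring cyclopropane.

Step 11
Reactants: 15 2-[(1S,2R,5R)-1,2-dimethylbicyclo[3.1.0]hexan-2-yl]-5-methylphenol
Product: 16 2,4-dibromo-6-[(1S,2R,5R)-1,2-dimethylbicyclo[3.1.0]hexan-2-yl]-3-methylphenol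
Conditions: N-bromosuccinimide (2.1 equiv), NaHCO3 (solid), MeCN, 0 °C → rt, dark
Reagents that add atoms: N-bromosuccinimide, O=C1CCC(=O)N1Br
Why: Electrophilic aromatic bromination, in which the hydroxyl group activates its free para and ortho positions (the only other free ring position is meta to OH), while solid NaHCO3 removes traces of HBr that could open the cyclopropane.

**Compound list**

1 | 2-methylcyclohex-2-en-1-one | CC1=CCCCC1=O | starting material
2 | (R)-2-methylcyclohex-2-en-1-ol | O[C@@H]1CCCC=C1C | intermediate
3 | diiodomethane | ICI | starting material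
4 | (1S,2R,6R)-1-methylbicyclo[4.1.0]heptan-2-ol | O[C@@H]1CCC[C@@H]2C[C@]12C | intermediate
5 | (1S,6R)-1-methylbicyclo[4.1.0]heptan-2-one | O=C1CCC[C@@H]2C[C@]12C | intermediate
6 | 2-bromo-5-methylanisole (1-bromo-2-methoxy-4-methylbenzene) | COc1cc(C)ccc1Br | starting material
7 | (1S,3RS,6R)-3-(2-methoxy-4-methylphenyl)-1-methylbicyclo[4.1.0]heptan-2-one (C3 epimers) | O=C1C(c2ccc(C)cc2OC)CC[C@@H]2C[C@]12C | intermediate
8 | potassium (1S,6R)-3-(2-methoxy-4-methylphenyl)-1-methylbicyclo[4.1.0]hept-2-en-2-olate | [K+].[O-]C1=C(c2ccc(C)cc2OC)CC[C@@H]2C[C@]12C | intermediate (not isolated)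
9 | (1S,6R)-3-(2-methoxy-4-methylphenyl)-1-methylbicyclo[4.1.0]hept-2-en-2-yl trifluoromethanesulfonate | FC(F)(F)S(=O)(=O)OC1=C(c2ccc(C)cc2OC)CC[C@@H]2C[C@]12C | intermediate
10 | (1S,6R)-3-(2-methoxy-4-methylphenyl)-1-methylbicyclo[4.1.0]hept-2-ene | C1=C(c2ccc(C)cc2OC)CC[C@@H]2C[C@]12C | intermediate
11 | (1S,2R,4R,7R)-4-(2-methoxy-4-methylphenyl)-1-methyl-3-oxatricyclo[5.1.0.0^2,4]octane (oxygen anti to the cyclopropane CH2) | COc1cc(C)ccc1[C@]12CC[C@@H]3C[C@]3(C)[C@H]1O2 | intermediate
12 | (1S,2S,5R)-2-(2-methoxy-4-methylphenyl)-1-methylbicyclo[3.1.0]hexane-2-carbaldehyde | COc1cc(C)ccc1[C@]1(C=O)CC[C@@H]2C[C@@]21C | intermediate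
13 | {(E)-[(1S,2S,5R)-2-(2-methoxy-4-methylphenyl)-1-methylbicyclo[3.1.0]hexan-2-yl]methylidene}hydrazine | COc1cc(C)ccc1[C@]1(/C=N/N)CC[C@@H]2C[C@@]21C | intermediate (not isolated)
14 | 1-[(1S,2R,5R)-1,2-dimethylbicyclo[3.1.0]hexan-2-yl]-2-methoxy-4-methylbenzene | COc1cc(C)ccc1[C@]1(C)CC[C@@H]2C[C@@]21C | intermediate
15 | 2-[(1S,2R,5R)-1,2-dimethylbicyclo[3.1.0]hexan-2-yl]-5-methylphenol | Cc1ccc([C@]2(C)CC[C@@H]3C[C@@]32C)c(O)c1 | intermediate
16 | 2,4-dibromo-6-[(1S,2R,5R)-1,2-dimethylbicyclo[3.1.0]hexan-2-yl]-3-methylphenol | Cc1c(Br)cc([C@]2(C)CC[C@@H]3C[C@@]32C)c(O)c1Br | target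

**Step count and risks**

Total step count: 11. Longest linear sequence: 11 steps (1 → 16); compounds 3 and 6 are bought and used as such.

Steps most likely to fail:

Step 8. A hydride shift to the ketone may outrun the shift of the ring carbon, or the benzylic cation may live long enough for the facial information of the oxirane to be lost. The fallback sets out from 10 and comes back at 12, and it replaces the cationic opening by a halohydrin semipinacol with two inversions. N-Bromosuccinimide in acetone–water at 0 °C should add bromine anti to the cyclopropane and water at the benzylic carbon, giving (1S,2R,3S,6R)-2-bromo-3-(2-methoxy-4-methylphenyl)-1-methylbicyclo[4.1.0]heptan-3-ol F1. K2CO3 in MeOH closes this to the syn epoxide (1S,2S,4S,7R)-4-(2-methoxy-4-methylphenyl)-1-methyl-3-oxatricyclo[5.1.0.0^2,4]octane F2. LiBr with hexamethylphosphoramide in toluene at 80 °C opens F2 at the benzylic carbon with inversion to lithium (1S,2S,3R,6R)-3-bromo-3-(2-methoxy-4-methylphenyl)-1-methylbicyclo[4.1.0]heptan-2-olate F3, which is not isolated. In its diequatorial conformer only the ring bond to the cyclopropane carbon is antiperiplanar to C–Br, while the C–H bond is gauche, so the carbon shift expels bromide with a second inversion and no free cation. Two inversions on the syn epoxide lead to the same configuration as one inversion on the anti epoxide, that of 12.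

Step 7. The oxidant may fail to distinguish the two alkene faces well enough, or the electron-rich styrene oxide may open prematurely. The fallback sets out from 10 and comes back at 11, and it hands facial control from the substrate to a chiral dioxirane. This is a Shi epoxidation with the D-fructose-derived ketone 1,2:4,5-di-O-isopropylidene-β-D-erythro-2,3-hexodiulo-2,6-pyranose (0.3 equiv), KHSO5 (as Oxone, 2KHSO5·KHSO4·K2SO4), K2CO3 and Bu4NHSO4 in MeCN–dimethoxymethane–aqueous buffer at about pH 10.5 and 0 °C. The established sense of induction of this ketone for 1-arylcyclohexenes corresponds to the R,R oxirane needed here, so reagent and substrate preferences are matched, and the basic medium protects the epoxide. This fallback passes through no new compound (F0).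

Step 9. Hydrazone formation at the neopentyl-type formyl group may be incomplete, or the compound may suffer at 200 °C in strong base. The fallback sets out from 12 and comes back at 14 and is a Mozingo reduction. Ethane-1,2-dithiol with BF3·OEt2 in CH2Cl2 at 0 °C gives 2-[(1S,2S,5R)-2-(2-methoxy-4-methylphenyl)-1-methylbicyclo[3.1.0]hexan-2-yl]-1,3-dithiolane F4. Raney nickel (Ni) in refluxing EtOH then removes the sulfur and leaves the methyl group of 14; the cyclopropane is not conjugated and should survive.

**Further compounds**

F1 | step 8 | (1S,2R,3S,6R)-2-bromo-3-(2-methoxy-4-methylphenyl)-1-methylbicyclo[4.1.0]heptan-3-ol | COc1cc(C)ccc1[C@@]1(O)CC[C@@H]2C[C@]2(C)[C@H]1Br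
F2 | step 8 | (1S,2S,4S,7R)-4-(2-methoxy-4-methylphenyl)-1-methyl-3-oxatricyclo[5.1.0.0^2,4]octane | COc1cc(C)ccc1[C@@]12CC[C@@H]3C[C@]3(C)[C@@H]1O2
F3 | step 8 | lithium (1S,2S,3R,6R)-3-bromo-3-(2-methoxy-4-methylphenyl)-1-methylbicyclo[4.1.0]heptan-2-olate | COc1cc(C)ccc1[C@]1(Br)CC[C@@H]2C[C@]2(C)[C@@H]1[O-].[Li+]
F0 | step 7 | none | none
F4 | step 9 | 2-[(1S,2S,5R)-2-(2-methoxy-4-methylphenyl)-1-methylbicyclo[3.1.0]hexan-2-yl]-1,3-dithiolane | COc1cc(C)ccc1[C@]1(C3SCCS3)CC[C@@H]2C[C@@]21C
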